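**Plan**

1. Numbering: ring A is the benzoate ring (C1 CO2Me, C2 O‑prenyl, C4 CH3, C6 O‑aryl); ring B is C1′ (O to ring A), C2′ (CH2OH), C4′ and C6′ (OMe). The retrosynthesis cuts the two aryl O–CH3 bonds, then ring B at C5′–C6′, C3′–C4′ and C1′–C6′ (C2′–C3′ falls with them, as it stems from a 1,2‑vinyl shift), then the vinylic C1′–O(ring A) bond, then O–prenyl.
2. Enabling feature: ring B has its oxygens at C4′ and C6′ in a 1,3‑relationship about C5′–H (ynol ether carbon and ketene carbonyl), and C1′(O‑aryl)=C2′(CH2O)–C3′(H) is the chain of a β‑aryloxy vinylketene.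
3. Forward: ring A is bought complete and monoprenylated. Methyl vinyl ketone supplies C1′, C2′, C6′ and C3′ and formaldehyde the CH2OH carbon; the resulting bromo enone is joined to the ring A phenol by vinylic substitution, and the methyl group becomes the diazo carbon C3′.
4. Ring B, the only ring made, closes in step 11 against separately prepared (triisopropylsilyloxy)acetylene (C4′, C5′); desilylation and double O‑methylation finish the route.
5. Stereochemistry: there is none to set; the target is achiral, and the double‑bond geometry of the vinyl ether intermediates vanishes when C1′ becomes aromatic.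

Key step: step 11

Remark 1: the target has no stereocentre and no stereogenic double bond (the prenyl alkene carries two identical methyl groups), so no enantiocontrol is required.
Remark 2: (triisopropylsilyloxy)acetylene is not assumed to be purchasable and is made in steps 8–10. The Si–O bond is put in place before the triple bond, because O‑silylation of the parent ynolate would compete with C‑silylation to the silylketene.
Remark 3: compounds 9–12 are drawn as E isomers (acyl group trans to Br or O‑aryl); the Z isomers would serve equally.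

**Route**

Step 1
Reactants: 1 methyl 2,6-dihydroxy-4-methylbenzoate; 2 prenyl bromide (1-bromo-3-methylbut-2-ene)
Product: 3 methyl 2-hydroxy-4-methyl-6-(3-methylbut-2-enyloxy)benzoate
Conditions: K2CO3 (1.1 equiv), 2 (1.05 equiv, slow addition), acetone, rt to 40 °C
Reagents that add atoms: none
Why: Williamson etherification with one equivalent of the allylic bromide under weak base should stop largely at the mono‑ether, because the remaining phenol is held in a hydrogen bond to the ester carbonyl and is a poorer nucleophile, while carbonate in acetone favours O‑ over C‑prenylation.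

Step 2
Reactants: 4 methyl vinyl ketone; 5 formaldehyde (37% aqueous)
Product: 6 3-(hydroxymethyl)but-3-en-2-one
Conditions: DABCO (0.2 equiv), THF–H2O, rt
Reagents that add atoms: none
Why: Morita–Baylis–Hillman reaction in which the amine adds to the enone, the ammonium enolate is hydroxymethylated by formaldehyde and the amine is expelled again, a known access to this α‑(hydroxymethyl) enone.

Step 3
Reactants: 6 3-(hydroxymethyl)but-3-en-2-one
Product: 7 3-[(tert-butyldimethylsilyloxy)methyl]but-3-en-2-one
Conditions: TBSCl, imidazole, CH2Cl2, 0 °C to rt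
Reagents that add atoms: tert-butyldimethylsilyl chloride (CC(C)(C)[Si](C)(C)Cl)
Why: Standard imidazole‑promoted silylation of a primary alcohol, needed so that no hydroxyl group can later trap the ketene.

Step 4
Reactants: 7 3-[(tert-butyldimethylsilyloxy)methyl]but-3-en-2-one
Product: 9 (E)-4-bromo-3-[(tert-butyldimethylsilyloxy)methyl]but-3-en-2-one, via dibromo ketone 8 (not isolated)
Conditions: Br2 (1.05 equiv), CH2Cl2, −78 to 0 °C; then Et3N (1.5 equiv), 0 °C to rt
Reagents that add atoms: bromine (BrBr)
Why: Bromination–dehydrobromination, as used to turn α‑substituted acroleins and enones into β‑bromo enones, since the tertiary α‑bromide of 8 is lost together with the acidified proton of the CH2Br group and the isomer with bromine trans to acetyl is expected to prevail.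

Step 5
Reactants: 3 methyl 2-hydroxy-4-methyl-6-(3-methylbut-2-enyloxy)benzoate; 9 (E)-4-bromo-3-[(tert-butyldimethylsilyloxy)methyl]but-3-en-2-one
Product: 10 methyl 2-{(E)-2-[(tert-butyldimethylsilyloxy)methyl]-3-oxobut-1-enyloxy}-4-methyl-6-(3-methylbut-2-enyloxy)benzoate
Conditions: 9 (1.2 equiv), Cs2CO3 (1.5 equiv), DMF, 0 °C to rt
Reagents that add atoms: none
Why: Nucleophilic vinylic substitution by conjugate addition–elimination, in which the phenoxide adds to the β‑carbon of the bromo enone and the enolate expels bromide (a far better leaving group than the silanolate), forming the C1′–O bond without any aryl–oxygen coupling.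

Step 6
Reactants: 10 methyl 2-{(E)-2-[(tert-butyldimethylsilyloxy)methyl]-3-oxobut-1-enyloxy}-4-methyl-6-(3-methylbut-2-enyloxy)benzoate
Product: 11 methyl 2-{(E)-2-[(tert-butyldimethylsilyloxy)methyl]-6,6,6-trifluoro-3,5-dioxohex-1-enyloxy}-4-methyl-6-(3-methylbut-2-enyloxy)benzoate
Conditions: LiHMDS (1.1 equiv), THF, −78 °C; CF3CO2CH2CF3 (1.2 equiv), −78 °C, 10 min; cold dilute HCl work-up, crude product used at once
Reagents that add atoms: 2,2,2-trifluoroethyl trifluoroacetate (O=C(OCC(F)(F)F)C(F)(F)F)
Why: Kinetic lithium enolate formation at the methyl group, the only enolisable position, followed by Claisen‑type C‑acylation with the activated trifluoroacetate gives the β‑diketone that activates the future C3′ for diazo transfer.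

Step 7
Reactants: 11 methyl 2-{(E)-2-[(tert-butyldimethylsilyloxy)methyl]-6,6,6-trifluoro-3,5-dioxohex-1-enyloxy}-4-methyl-6-(3-methylbut-2-enyloxy)benzoate
Product: 12 methyl 2-{(E)-4-diazo-2-[(tert-butyldimethylsilyloxy)methyl]-3-oxobut-1-enyloxy}-4-methyl-6-(3-methylbut-2-enyloxy)benzoate
Conditions: MsN3 (1.5 equiv), Et3N (1.5 equiv), H2O (1 equiv), MeCN, rt
Reagents that add atoms: methanesulfonyl azide (CS(=O)(=O)N=[N+]=[N-])
Why: Detrifluoroacetylative diazo transfer (Regitz type), in which the diketone enolate adds to the sulfonyl azide and the adduct fragments with loss of the trifluoroacetyl group as its sulfonamide, the dependable way to α′‑diazo enones where acid chloride and diazomethane chemistry attacks the double bond.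

Step 8
Reactants: 13 tetrahydrofuran
Product: 15 triisopropyl(vinyloxy)silane, via lithium ethenolate 14 (not isolated)
Conditions: n-BuLi, THF (reactant and solvent), rt, 16 h; then TIPSCl, DMPU, 0 °C to rt
Reagents that add atoms: triisopropylsilyl chloride (CC(C)[Si](Cl)(C(C)C)C(C)C)
Why: α‑Lithiated tetrahydrofuran undergoes the known [3+2] cycloreversion to ethylene and the lithium enolate of acetaldehyde, which is O‑silylated by the bulky chlorosilane in the standard preparation of silyl vinyl ethers.

Step 9
Reactants: 15 triisopropyl(vinyloxy)silane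
Product: 17 (Z)-(2-bromovinyloxy)triisopropylsilane, via dibromo ether 16 (not isolated)
Conditions: Br2 (1.0 equiv), CH2Cl2, −78 °C; then i-Pr2NEt (1.5 equiv), −78 °C to rt
Reagents that add atoms: bromine (BrBr)
Why: Bromine addition to the enol ether followed by amine‑induced loss of HBr from the labile α‑bromo ether follows the known preparation of (Z)-2-bromovinyl ethyl and trimethylsilyl ethers, and the bulky silyl group should suppress desilylation by bromide.

Step 10
Reactants: 17 (Z)-(2-bromovinyloxy)triisopropylsilane
Product: 19 (triisopropylsilyloxy)acetylene, via lithium acetylide 18 (not isolated)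
Conditions: LDA (2.2 equiv), THF, −78 °C; H2O quench at −78 °C; distillation under reduced pressure, stored cold under argon
Reagents that add atoms: none
Why: Base‑induced dehydrobromination of a 2‑halovinyl ether is the classical alkynyl ether synthesis, the second equivalent of amide holds the product as its acetylide until the quench, and no O‑ versus C‑silylation question arises because the Si–O bond already exists.

Step 11
Reactants: 12 methyl 2-{(E)-4-diazo-2-[(tert-butyldimethylsilyloxy)methyl]-3-oxobut-1-enyloxy}-4-methyl-6-(3-methylbut-2-enyloxy)benzoate; 19 (triisopropylsilyloxy)acetylene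
Product: 24 methyl 2-{2-[(tert-butyldimethylsilyloxy)methyl]-6-hydroxy-4-(triisopropylsilyloxy)phenoxy}-4-methyl-6-(3-methylbut-2-enyloxy)benzoate, via vinylketene 20 (not isolated), via vinylcyclobutenone 21 (not isolated), via dienylketene 22 (not isolated), via cyclohexadienone 23 (not isolated)
Conditions: 19 (2.5 equiv), hν (365 nm), degassed ClCH2CH2Cl, rt until 12 is consumed; then 80 °C, 4–6 h
Reagents that add atoms: none
Why: Irradiation of the α′‑diazo enone at a wavelength that ring A does not absorb expels dinitrogen and the β‑aryloxyvinyl group shifts from the carbonyl carbon to the carbene carbon (photo‑Wolff rearrangement, creating C2′–C3′) to give vinylketene 20, whose ketene C=C bond undergoes [2+2] cycloaddition with the electron‑rich alkyne 19 to form vinylcyclobutenone 21 (C5′–C6′ and C3′–C4′). On warming, 21 opens by 4π‑electrocyclic cleavage of its C3′–C6′ bond to dienylketene 22, and ring B closes by thermal disrotatory 6π‑electrocyclisation between the ketene carbon and the aryloxy‑bearing vinyl carbon (C1′–C6′) to give cyclohexadienone 23, which tautomerises to the phenol. This is the diazo ketone form of the Danheiser benzannulation, known for α,β‑unsaturated and heteroaryl diazo ketones with triisopropylsiloxyalkynes, so only the molecule is new. No stereocentre survives, since the sp3 carbons of 21 and 23 are transient and the geometry of the C1′=C2′ bond is lost when C1′ becomes aromatic. The step needs one regiochemistry in the [2+2] event, ketene carbonyl carbon to the unsubstituted alkyne carbon, and the oxygen lone pair of 19 secures it by making that carbon the nucleophilic terminus, which places the siloxy group at C4′ meta to the new C6′ hydroxyl with C5′–H between them. Ketene capture by a nucleophile is excluded because the hydroxymethyl group is silylated, and the prenyl ether and the benzoate are not excited at 365 nm.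

Step 12
Reactants: 24 methyl 2-{2-[(tert-butyldimethylsilyloxy)methyl]-6-hydroxy-4-(triisopropylsilyloxy)phenoxy}-4-methyl-6-(3-methylbut-2-enyloxy)benzoate
Product: 25 methyl 2-[2,4-dihydroxy-6-(hydroxymethyl)phenoxy]-4-methyl-6-(3-methylbut-2-enyloxy)benzoate
Conditions: TBAF (2.4 equiv), AcOH (2.4 equiv), THF, 0 °C to rt, argon
Reagents that add atoms: none
Why: Fluoride‑mediated desilylation cleaves both the aryl triisopropylsilyl ether and the primary tert‑butyldimethylsilyl ether, and the acetic acid buffer should keep the liberated C6′ phenoxide from attacking the hindered ring A ester or its ipso carbon.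

Step 13
Reactants: 25 methyl 2-[2,4-dihydroxy-6-(hydroxymethyl)phenoxy]-4-methyl-6-(3-methylbut-2-enyloxy)benzoate
Product: 26 methyl 2-[2-(hydroxymethyl)-4,6-dimethoxyphenoxy]-4-methyl-6-(3-methylbut-2-enyloxy)benzoate
Conditions: MeI (3 equiv), K2CO3 (3 equiv), acetone, rt to 40 °C
Reagents that add atoms: iodomethane (CI)
Why: Williamson methylation under carbonate deprotonates only the two phenols and not the far less acidic benzylic alcohol, so both aryl methyl ethers should form while the hydroxymethyl group stays free.

**Compound list**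

1 | methyl 2,6-dihydroxy-4-methylbenzoate | COC(=O)c1c(O)cc(C)cc1O | starting material
2 | prenyl bromide (1-bromo-3-methylbut-2-ene) | CC(C)=CCBr | starting material
3 | methyl 2-hydroxy-4-methyl-6-(3-methylbut-2-enyloxy)benzoate | COC(=O)c1c(O)cc(C)cc1OCC=C(C)C | intermediate
4 | methyl vinyl ketone (but-3-en-2-one) | CC(=O)C=C | starting material
5 | formaldehyde | C=O | starting material
6 | 3-(hydroxymethyl)but-3-en-2-one | CC(=O)C(=C)CO | intermediate
7 | 3-[(tert-butyldimethylsilyloxy)methyl]but-3-en-2-one | CC(=O)C(=C)CO[Si](C)(C)C(C)(C)C | intermediate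
8 | 3,4-dibromo-3-[(tert-butyldimethylsilyloxy)methyl]butan-2-one (racemic, not isolated) | CC(=O)C(Br)(CBr)CO[Si](C)(C)C(C)(C)C | intermediate
9 | (E)-4-bromo-3-[(tert-butyldimethylsilyloxy)methyl]but-3-en-2-one | CC(=O)/C(CO[Si](C)(C)C(C)(C)C)=C/Br | intermediate
10 | methyl 2-{(E)-2-[(tert-butyldimethylsilyloxy)methyl]-3-oxobut-1-enyloxy}-4-methyl-6-(3-methylbut-2-enyloxy)benzoate | CC(=O)/C(CO[Si](C)(C)C(C)(C)C)=C/Oc1cc(C)cc(OCC=C(C)C)c1C(=O)OC | intermediate
11 | methyl 2-{(E)-2-[(tert-butyldimethylsilyloxy)methyl]-6,6,6-trifluoro-3,5-dioxohex-1-enyloxy}-4-methyl-6-(3-methylbut-2-enyloxy)benzoate | O=C(CC(=O)/C(CO[Si](C)(C)C(C)(C)C)=C/Oc1cc(C)cc(OCC=C(C)C)c1C(=O)OC)C(F)(F)F | intermediate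
12 | methyl 2-{(E)-4-diazo-2-[(tert-butyldimethylsilyloxy)methyl]-3-oxobut-1-enyloxy}-4-methyl-6-(3-methylbut-2-enyloxy)benzoate | [N-]=[N+]=CC(=O)/C(CO[Si](C)(C)C(C)(C)C)=C/Oc1cc(C)cc(OCC=C(C)C)c1C(=O)OC | intermediate
13 | tetrahydrofuran | C1CCOC1 | starting material
14 | lithium ethenolate (not isolated) | [Li+].[O-]C=C | intermediate
15 | triisopropyl(vinyloxy)silane | C=CO[Si](C(C)C)(C(C)C)C(C)C | intermediate
16 | (1,2-dibromoethoxy)triisopropylsilane (racemic, not isolated) | BrCC(Br)O[Si](C(C)C)(C(C)C)C(C)C | intermediate
17 | (Z)-(2-bromovinyloxy)triisopropylsilane | Br/C=C\O[Si](C(C)C)(C(C)C)C(C)C | intermediate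
18 | lithium (triisopropylsilyloxy)acetylide (not isolated) | [Li]C#CO[Si](C(C)C)(C(C)C)C(C)C | intermediate
19 | (triisopropylsilyloxy)acetylene [(ethynyloxy)triisopropylsilane] | C#CO[Si](C(C)C)(C(C)C)C(C)C | intermediate
20 | methyl 2-{(Z)-2-[(tert-butyldimethylsilyloxy)methyl]-4-oxobuta-1,3-dienyloxy}-4-methyl-6-(3-methylbut-2-enyloxy)benzoate (vinylketene, not isolated) | O=C=C/C(CO[Si](C)(C)C(C)(C)C)=C/Oc1cc(C)cc(OCC=C(C)C)c1C(=O)OC | intermediate
21 | 4-[1-aryloxy-3-(tert-butyldimethylsilyloxy)prop-1-en-2-yl]-3-(triisopropylsilyloxy)cyclobut-2-enone, aryl = ring A (racemic, not isolated) | O=C1C=C(O[Si](C(C)C)(C(C)C)C(C)C)C1/C(CO[Si](C)(C)C(C)(C)C)=C/Oc2cc(C)cc(OCC=C(C)C)c2C(=O)OC | intermediate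
22 | 6-aryloxy-5-[(tert-butyldimethylsilyloxy)methyl]-3-(triisopropylsilyloxy)hexa-1,3,5-trien-1-one with the ketene and the C5=C6 unit cis on C3=C4, aryl = ring A (dienylketene, not isolated) | O=C=C/C(O[Si](C(C)C)(C(C)C)C(C)C)=C\C(CO[Si](C)(C)C(C)(C)C)=C\Oc1cc(C)cc(OCC=C(C)C)c1C(=O)OC | intermediate
23 | 6-aryloxy-5-[(tert-butyldimethylsilyloxy)methyl]-3-(triisopropylsilyloxy)cyclohexa-2,4-dienone, aryl = ring A (racemic, not isolated) | O=C1C=C(O[Si](C(C)C)(C(C)C)C(C)C)C=C(CO[Si](C)(C)C(C)(C)C)C1Oc2cc(C)cc(OCC=C(C)C)c2C(=O)OC | intermediate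
24 | methyl 2-{2-[(tert-butyldimethylsilyloxy)methyl]-6-hydroxy-4-(triisopropylsilyloxy)phenoxy}-4-methyl-6-(3-methylbut-2-enyloxy)benzoate | COC(=O)c1c(OCC=C(C)C)cc(C)cc1Oc1c(CO[Si](C)(C)C(C)(C)C)cc(O[Si](C(C)C)(C(C)C)C(C)C)cc1O | intermediate
25 | methyl 2-[2,4-dihydroxy-6-(hydroxymethyl)phenoxy]-4-methyl-6-(3-methylbut-2-enyloxy)benzoate | COC(=O)c1c(OCC=C(C)C)cc(C)cc1Oc1c(CO)cc(O)cc1O | intermediate
26 | methyl 2-[2-(hydroxymethyl)-4,6-dimethoxyphenoxy]-4-methyl-6-(3-methylbut-2-enyloxy)benzoate | COC(=O)c1c(OCC=C(C)C)cc(C)cc1Oc1c(CO)cc(OC)cc1OC | target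

**Step count and risks**

Total step count: 13. Longest linear sequence: 9 steps (steps 2, 3, 4, 5, 6, 7, 11, 12 and 13, from methyl vinyl ketone).

Steps most likely to fail:

Step 11 (key step). The vinylketene may oligomerise before it meets the alkyne, light may cleave the aryl prenyl ether of ring A, or the sequence may stall at the cyclobutenone stage and decompose on prolonged heating. The fallback gives up the benzannulation and sets out from 3. Bromination of 3,5-dimethoxybenzaldehyde with NBS in acetonitrile should give 2-bromo-3,5-dimethoxybenzaldehyde F1, in which the halogen sits ortho to the formyl group. Copper‑catalysed Ullmann ether coupling of 3 with F1 (CuI, N,N-dimethylglycine, Cs2CO3, dioxane, 100 °C) should give the diaryl ether aldehyde methyl 2-(2-formyl-4,6-dimethoxyphenoxy)-4-methyl-6-(3-methylbut-2-enyloxy)benzoate F2. Sodium borohydride in methanol at 0 °C would then reduce the aldehyde and leave the hindered methyl ester, so the fallback comes back to the route at 26.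

Step 10. The silyl ynol ether may be lost through silyl transfer at the acetylide stage, through isomerisation to the silylketene, or through oligomerisation during isolation; desilylation during the bromination of step 9 would have the same consequence. The fallback replaces the siloxyalkyne by an alkoxyalkyne that already carries the C4′ methyl group and sets out from 12. Methoxyacetylene F3 is distilled (bp about 23 °C) from the reaction of chloroacetaldehyde dimethyl acetal with sodium amide in liquid ammonia, the classical alkoxyacetylene preparation. It would be used in excess with 12 under the light‑then‑heat conditions of step 11 in a sealed vessel, and should give the phenol methyl 2-{2-[(tert-butyldimethylsilyloxy)methyl]-6-hydroxy-4-methoxyphenoxy}-4-methyl-6-(3-methylbut-2-enyloxy)benzoate F4. Methylation of the single phenol with iodomethane and potassium carbonate in acetone should give methyl 2-{2-[(tert-butyldimethylsilyloxy)methyl]-4,6-dimethoxyphenoxy}-4-methyl-6-(3-methylbut-2-enyloxy)benzoate F5, and TBAF in THF would remove the silyl group, so the fallback comes back at 26.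

Step 5. Addition of the hindered, hydrogen‑bonded phenoxide to the α‑branched bromo enone may be slow, so that base‑induced decomposition of the bromo enone takes over. The fallback changes the electrophile and sets out from 9. Sodium benzenesulfinate in DMF at rt should replace bromide by addition–elimination to give (E)-4-(phenylsulfonyl)-3-[(tert-butyldimethylsilyloxy)methyl]but-3-en-2-one F6, a doubly activated alkene. Phenol 3 with Cs2CO3 in acetonitrile should then add at the sulfonyl‑bearing carbon and expel sulfinate, so the fallback comes back at 10.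

Further compounds
F1 | step 11 | 2-bromo-3,5-dimethoxybenzaldehyde | O=Cc1cc(OC)cc(OC)c1Br
F2 | step 11 | methyl 2-(2-formyl-4,6-dimethoxyphenoxy)-4-methyl-6-(3-methylbut-2-enyloxy)benzoate | COC(=O)c1c(OCC=C(C)C)cc(C)cc1Oc1c(C=O)cc(OC)cc1OC
F3 | step 10 | methoxyacetylene | C#COC
F4 | step 10 | methyl 2-{2-[(tert-butyldimethylsilyloxy)methyl]-6-hydroxy-4-methoxyphenoxy}-4-methyl-6-(3-methylbut-2-enyloxy)benzoate | COC(=O)c1c(OCC=C(C)C)cc(C)cc1Oc1c(CO[Si](C)(C)C(C)(C)C)cc(OC)cc1O
F5 | step 10 | methyl 2-{2-[(tert-butyldimethylsilyloxy)methyl]-4,6-dimethoxyphenoxy}-4-methyl-6-(3-methylbut-2-enyloxy)benzoate | COC(=O)c1c(OCC=C(C)C)cc(C)cc1Oc1c(CO[Si](C)(C)C(C)(C)C)cc(OC)cc1OC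
F6 | step 5 | (E)-4-(phenylsulfonyl)-3-[(tert-butyldimethylsilyloxy)methyl]but-3-en-2-one | CC(=O)/C(CO[Si](C)(C)C(C)(C)C)=C/S(=O)(=O)c1ccccc1
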